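**Plan**

- Cuts (core locants O1, C2, C3, C3a, C4, O5, C6, C7, C7a; primes for the pendant ring): the catechol ketals; O1′–C2′ and C5′–C6′ of the pendant pyranone; O5–C6 of the fused pyranone; O1–C7a together with C3a–C4 (C4 is carbon monoxide); C7–C7a; C2–C3.
- Enabling feature: the dihydrofuran ring holds a tetrasubstituted enol-ether double bond C3a=C7a, with the ring oxygen O1 on C7a and the lactone carbonyl carbon C4 on C3a on opposite sides. This is the footprint of an alkyne that has taken up a hydroxyl oxygen and CO across the triple bond.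
- Forward: C2–C3 joins an aryl aldehyde to a C4 propargyl unit, and C7–C7a coupling completes the diyne–ene chain. The dihydrofuran then closes with carbonylation, followed by the fused pyranone, then the pendant pyranone from the C3 hydroxymethyl arm. The catechols are freed last.
- Stereochemistry: C3 derives from an (S)-propargylic mesylate (asymmetric transfer hydrogenation) and is transferred with net inversion through an allenylzinc. C2 is set anti to it in the same addition. The anti alcohol becomes the trans-(2S,3S) ring, and no later step breaks a bond at C2 or C3.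

Key step: step 13

Remark: Ar = 2,2-dimethyl-1,3-benzodioxol-5-yl and TBS = tert-butyldimethylsilyl; core locants are also used for the matching atoms of earlier intermediates; the (R,R)-catalyst of step 8 is chosen on the assumption that the alkynyl group of the ynone takes the place an aryl group occupies in the usual transfer-hydrogenation transition state.

**Route**

Step 1
Reactants: 1 3,4-dihydroxybenzaldehyde
Product: 2 acetonide aldehyde 2,2-dimethyl-1,3-benzodioxole-5-carbaldehyde (ArCHO)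
Conditions: 2,2-dimethoxypropane, p-TsOH (cat.), toluene, reflux, MeOH removed over 4 Å MS
Reagents that add atoms: 2,2-dimethoxypropane, COC(C)(C)OC
Why: Acid-catalysed transketalisation of the catechol with the dimethyl ketal, driven by removal of methanol, should close the five-membered 2,2-dimethylbenzodioxole and leave the aldehyde free after aqueous work-up.

Step 2
Reactants: 2 ArCHO
Product: 3 enal (2E)-3-Ar-prop-2-enal
Conditions: Ph3P=CHCHO, toluene, 80 °C
Reagents that add atoms: (triphenylphosphoranylidene)acetaldehyde, O=CC=P(c1ccccc1)(c1ccccc1)c1ccccc1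
Why: Wittig olefination with the stabilised formylmethylene ylide should give the E-enal, since stabilised ylides react through the trans oxaphosphetane.

Step 3
Reactants: 3 enal
Product: 4 dibromodiene 5-[(1E)-4,4-dibromobuta-1,3-dien-1-yl]-2,2-dimethyl-1,3-benzodioxole
Conditions: CBr4, PPh3, CH2Cl2, 0 °C
Reagents that add atoms: carbon tetrabromide, BrC(Br)(Br)Br
Why: Corey–Fuchs (Ramirez) dibromo-olefination with the ylide formed in situ from PPh3 and CBr4 runs under neutral conditions that the ketal and the E-alkene tolerate.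

Step 4
Reactants: 4 dibromodiene
Product: 5 bromoenyne 5-[(1E)-4-bromobut-1-en-3-yn-1-yl]-2,2-dimethyl-1,3-benzodioxole
Conditions: DBU, DMSO, 15–20 °C
Reagents that add atoms: none
Why: DBU-mediated anti-elimination of HBr from a conjugated 1,1-dibromoalkene is a known way to stop the Corey–Fuchs sequence at the 1-bromoalkyne, the amidine base being unable to exchange the remaining bromine.

Step 5
Reactants: 6 methyl glycolate
Product: 7 methyl 2-(tert-butyldimethylsilyloxy)acetate
Conditions: TBSCl, imidazole, CH2Cl2, 0 °C → rt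
Reagents that add atoms: tert-butyldimethylsilyl chloride, CC(C)(C)[Si](C)(C)Cl
Why: Imidazole-promoted silylation of a primary alcohol (Corey conditions) is routine and leaves the ester alone.

Step 6
Reactants: 7 methyl 2-(tert-butyldimethylsilyloxy)acetate
Product: 8 Weinreb amide 2-(tert-butyldimethylsilyloxy)-N-methoxy-N-methylacetamide
Conditions: MeNH(OMe)·HCl, i-PrMgCl, THF, −20 → 0 °C
Reagents that add atoms: N,O-dimethylhydroxylamine hydrochloride, CNOC.Cl
Why: Weinreb amide formation from a methyl ester with the chloromagnesium amide of N,O-dimethylhydroxylamine is standard and compatible with the silyl ether.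

Step 7
Reactants: 8 Weinreb amide; 9 trimethylsilylacetylene
Product: 11 ynone 1-(tert-butyldimethylsilyloxy)-4-(trimethylsilyl)but-3-yn-2-one, via lithium (trimethylsilyl)acetylide 10 (not isolated)
Conditions: 9, n-BuLi, THF, −78 °C; then 8, −78 → 0 °C; aq. NH4Cl
Reagents that add atoms: none
Why: Weinreb ketone synthesis, in which the lithium acetylide adds once and the chelated tetrahedral adduct holds until work-up, so the ynone should form without over-addition.

Step 8
Reactants: 11 ynone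
Product: 12 (2S)-1-(tert-butyldimethylsilyloxy)-4-(trimethylsilyl)but-3-yn-2-ol
Conditions: Ru[(R,R)-TsDPEN](p-cymene) (1 mol%), i-PrOH, rt
Reagents that add atoms: none
Why: Noyori asymmetric transfer hydrogenation of an ynone, in which the Ru–H/N–H pair delivers hydrogen to the carbonyl face that places the alkynyl group next to the arene ligand, which with the (R,R)-catalyst should set the carbinol centre as S (CH2OTBS outranks the alkynyl carbon).

Step 9
Reactants: 12 (S)-propargylic alcohol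
Product: 13 (2S)-1-(tert-butyldimethylsilyloxy)-4-(trimethylsilyl)but-3-yn-2-yl methanesulfonate
Conditions: MsCl, Et3N, CH2Cl2, −78 → 0 °C
Reagents that add atoms: methanesulfonyl chloride, CS(=O)(=O)Cl
Why: O-sulfonylation forms no bond at carbon, so the S configuration is kept, and the propargylic mesylate is used directly.

Step 10
Reactants: 13 (S)-mesylate; 2 ArCHO
Product: 15 anti alcohol (1S,2R)-2-(TBSOCH2)-1-Ar-4-(trimethylsilyl)but-3-yn-1-ol, via allenylzinc 14 (not isolated)
Conditions: Pd(OAc)2 (5 mol%), PPh3 (5 mol%), Et2Zn, THF, −78 → −20 °C; aq. NH4Cl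
Reagents that add atoms: none
Why: Marshall–Tamaru propargylation, in which Pd(0) displaces the mesylate in an anti SN2′ sense, Pd-to-Zn exchange with retention gives the (P)-allenylzinc, and its cyclic SE2′ addition to the aldehyde (aryl group turned away from the CH2OTBS substituent) should set C3 by net inversion of the mesylate centre and C2 anti to it; the minor syn isomer should be removable by chromatography.

Step 11
Reactants: 15 anti alcohol
Product: 16 terminal alkyne (1S,2R)-2-(TBSOCH2)-1-Ar-but-3-yn-1-ol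
Conditions: K2CO3, MeOH, rt
Reagents that add atoms: none
Why: Carbonate-catalysed methanolysis cleaves the alkynyl C–Si bond selectively, the primary TBS ether and both stereocentres being inert to these conditions.

Step 12
Reactants: 16 terminal alkyne; 5 bromoenyne
Product: 17 diynene alcohol (1S,2R,7E)-2-(TBSOCH2)-1,8-di-Ar-oct-7-ene-3,5-diyn-1-ol
Conditions: CuCl (cat.), NH2OH·HCl, n-BuNH2, H2O–Et2O, 0 °C
Reagents that add atoms: none
Why: Cadiot–Chodkiewicz coupling of a terminal alkyne with a 1-bromoalkyne under Cu(I)/amine forms the unsymmetrical diyne (bond C7–C7a) and tolerates the free secondary alcohol.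

Step 13
Reactants: 17 diynene alcohol
Product: 18 methyl (4R,5S)-4-(TBSOCH2)-5-Ar-2-[(3E)-4-Ar-but-3-en-1-yn-1-yl]-4,5-dihydrofuran-3-carboxylate (trans)
Conditions: PdCl2(MeCN)2 (5 mol%), p-benzoquinone (1.5 equiv), CO (1 atm), MeOH, 0 °C → rt
Reagents that add atoms: carbon monoxide, [C-]#[O+]; methanol, CO
Why: Pd(II) coordinates the alkyne next to C3 and the C2 hydroxyl attacks C7a from the face opposite the metal, giving a dihydrofuranyl–palladium species at C3a; CO inserts into this C–Pd bond, methanol cleaves the acyl–palladium to the methyl ester, and benzoquinone reoxidises Pd(0). The closest known reaction type is the Pd(II)-catalysed oxidative cyclisation–methoxycarbonylation of alkynols (homopropargylic alcohols to dihydrofuran-3-carboxylates, 3-yne-1,2-diols to furan-3-carboxylates, 2-alkynylphenols to benzofuran-3-carboxylates). The dihydrofuran ring closes in a 5-endo-dig mode through the O1–C7a bond. No stereocentre is created: C2 and C3 of the anti alcohol enter the ring untouched and therefore stand trans. The step needs attack at C7a only, which the substrate secures because the hydroxyl cannot reach the distal alkyne or the alkene and a 4-exo closure at C3a is strained. It also needs carbonylation to outrun protodepalladation, which the CO atmosphere, the low temperature and the proton-accepting benzoquinone should secure; the enyne arm on C7a then sits cis to the new ester across C3a=C7a, as step 14 requires.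

Step 14
Reactants: 18 dihydrofuran ester
Product: 19 (2S,3R)-3-(TBSOCH2)-2-Ar-6-[(E)-2-Ar-ethenyl]-2,3-dihydro-4H-furo[3,2-c]pyran-4-one
Conditions: [JohnPhosAu(MeCN)]SbF6 (5 mol%), H2O (3 equiv), ClCH2CH2Cl, 50 °C
Reagents that add atoms: water, O
Why: Gold(I) π-activation of the remaining alkyne lets the cis ester carbonyl oxygen attack C6 in a 6-endo-dig mode (favoured by the cation-stabilising styryl group on C6), and the 2-methoxypyrylium–vinylgold species is hydrolysed by water with loss of methanol and protodeauration at C7, a demethylative lactonisation of the kind known for alkyl 2-alkynylbenzoates and enynoates.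

Step 15
Reactants: 19 silyl ether
Product: 20 alcohol (2S,3R)-3-(hydroxymethyl)-2-Ar-6-[(E)-2-Ar-ethenyl]-2,3-dihydro-4H-furo[3,2-c]pyran-4-one
Conditions: HF·pyridine, pyridine, THF, 0 °C → rt
Reagents that add atoms: none
Why: Fluoride cleavage of the primary silyl ether with pyridine-buffered HF avoids basic conditions that could open the pyranone, and the ketals are stable to it.

Step 16
Reactants: 20 alcohol
Product: 21 aldehyde (2S,3S)-2-Ar-6-[(E)-2-Ar-ethenyl]-4-oxo-2,3-dihydro-4H-furo[3,2-c]pyran-3-carbaldehyde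
Conditions: Dess–Martin periodinane, NaHCO3, CH2Cl2, 0 °C
Reagents that add atoms: none
Why: Dess–Martin oxidation stops at the aldehyde under buffered, base-free conditions, which matters because C3–H is now α to a carbonyl and β to the ring oxygen O1; the aldehyde is carried on without chromatography.

Step 17
Reactants: 22 2,2,6-trimethyl-4H-1,3-dioxin-4-one
Product: 24 silyl dienol ether trimethyl[(2,2-dimethyl-6-methylidene-6H-1,3-dioxin-4-yl)oxy]silane, via lithium dienolate 23 (not isolated)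
Conditions: LDA, THF, −78 °C; then TMSCl, −78 → 0 °C
Reagents that add atoms: chlorotrimethylsilane, C[Si](C)(C)Cl
Why: Kinetic γ-deprotonation of the dioxinone methyl group and O-silylation of the lithium dienolate is the standard route to this silyl dienol ether.

Step 18
Reactants: 21 aldehyde; 24 silyl dienol ether
Product: 25 aldol adduct 6-{2-hydroxy-2-[(2S,3R)-2-Ar-6-((E)-2-Ar-ethenyl)-4-oxo-2,3-dihydro-4H-furo[3,2-c]pyran-3-yl]ethyl}-2,2-dimethyl-4H-1,3-dioxin-4-one (both carbinol epimers)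
Conditions: BF3·OEt2, CH2Cl2, −78 °C; aq. NaHCO3
Reagents that add atoms: none
Why: Vinylogous Mukaiyama aldol addition, in which the BF3-activated aldehyde is attacked by the terminal methylidene carbon of the dienol ether (bond C5′–C6′) in a Lewis-acid process at −78 °C that should leave C3 unepimerised; the new carbinol centre forms without control and is removed in step 19.

Step 19
Reactants: 25 aldol adduct
Product: 26 keto-dioxinone 6-{2-oxo-2-[(2S,3S)-2-Ar-6-((E)-2-Ar-ethenyl)-4-oxo-2,3-dihydro-4H-furo[3,2-c]pyran-3-yl]ethyl}-2,2-dimethyl-4H-1,3-dioxin-4-one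
Conditions: Dess–Martin periodinane, NaHCO3, CH2Cl2, 0 °C → rt
Reagents that add atoms: none
Why: Dess–Martin oxidation of the secondary alcohol gives the β-keto dioxinone from either carbinol epimer, and should C3 equilibrate under these buffered conditions the trans ring is the more stable one.

Step 20
Reactants: 26 keto-dioxinone
Product: 28 hypholomine B bis(acetonide) (2S,3S)-2-Ar-6-[(E)-2-Ar-ethenyl]-3-(4-hydroxy-2-oxo-2H-pyran-6-yl)-2,3-dihydro-4H-furo[3,2-c]pyran-4-one, via acylketene 27 (not isolated)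
Conditions: toluene, 110 °C
Reagents that add atoms: none
Why: Thermal retro-[4+2] loss of acetone from the dioxinone gives an acylketene that is captured by the enol oxygen of the C6′ ketone (bond O1′–C2′), the standard closure to a 6-substituted 4-hydroxy-2-pyranone.

Step 21
Reactants: 28 hypholomine B bis(acetonide)
Product: 29 hypholomine B
Conditions: TFA–H2O (9:1), 0 °C → rt
Reagents that add atoms: none
Why: Aqueous acid hydrolyses both catechol ketals without deprotonating C2 or C3, and should acid reversibly ionise the benzylic C2–O1 bond, reclosure would favour the more stable trans ring.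

**Compound list**

1 | 3,4-dihydroxybenzaldehyde | O=Cc1ccc(O)c(O)c1 | starting material
2 | 2,2-dimethyl-1,3-benzodioxole-5-carbaldehyde | O=Cc1ccc2OC(C)(C)Oc2c1 | intermediate
3 | (2E)-3-(2,2-dimethyl-1,3-benzodioxol-5-yl)prop-2-enal | O=C/C=C/c1ccc2OC(C)(C)Oc2c1 | intermediate
4 | 5-[(1E)-4,4-dibromobuta-1,3-dien-1-yl]-2,2-dimethyl-1,3-benzodioxole | BrC(Br)=C/C=C/c1ccc2OC(C)(C)Oc2c1 | intermediate
5 | 5-[(1E)-4-bromobut-1-en-3-yn-1-yl]-2,2-dimethyl-1,3-benzodioxole | BrC#C/C=C/c1ccc2OC(C)(C)Oc2c1 | intermediate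
6 | methyl glycolate | COC(=O)CO | starting material
7 | methyl 2-(tert-butyldimethylsilyloxy)acetate | COC(=O)CO[Si](C)(C)C(C)(C)C | intermediate
8 | 2-(tert-butyldimethylsilyloxy)-N-methoxy-N-methylacetamide | CON(C)C(=O)CO[Si](C)(C)C(C)(C)C | intermediate
9 | trimethylsilylacetylene | C#C[Si](C)(C)C | starting material
10 | lithium (trimethylsilyl)acetylide | [Li]C#C[Si](C)(C)C | intermediate (not isolated)
11 | 1-(tert-butyldimethylsilyloxy)-4-(trimethylsilyl)but-3-yn-2-one | C[Si](C)(C)C#CC(=O)CO[Si](C)(C)C(C)(C)C | intermediate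
12 | (2S)-1-(tert-butyldimethylsilyloxy)-4-(trimethylsilyl)but-3-yn-2-ol | C[Si](C)(C)C#C[C@H](O)CO[Si](C)(C)C(C)(C)C | intermediate
13 | (2S)-1-(tert-butyldimethylsilyloxy)-4-(trimethylsilyl)but-3-yn-2-yl methanesulfonate | C[Si](C)(C)C#C[C@H](OS(C)(=O)=O)CO[Si](C)(C)C(C)(C)C | intermediate
14 | (P)-ethyl[4-(tert-butyldimethylsilyloxy)-1-(trimethylsilyl)buta-1,2-dien-1-yl]zinc | CC[Zn]C([Si](C)(C)C)=[C@@]=C([H])CO[Si](C)(C)C(C)(C)C | intermediate (not isolated)
15 | (1S,2R)-2-[(tert-butyldimethylsilyloxy)methyl]-1-(2,2-dimethyl-1,3-benzodioxol-5-yl)-4-(trimethylsilyl)but-3-yn-1-ol (anti) | CC(C)(C)[Si](C)(C)OC[C@@H](C#C[Si](C)(C)C)[C@H](O)c1ccc2OC(C)(C)Oc2c1 | intermediate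
16 | (1S,2R)-2-[(tert-butyldimethylsilyloxy)methyl]-1-(2,2-dimethyl-1,3-benzodioxol-5-yl)but-3-yn-1-ol | CC(C)(C)[Si](C)(C)OC[C@@H](C#C)[C@H](O)c1ccc2OC(C)(C)Oc2c1 | intermediate
17 | (1S,2R,7E)-2-[(tert-butyldimethylsilyloxy)methyl]-1,8-bis(2,2-dimethyl-1,3-benzodioxol-5-yl)oct-7-ene-3,5-diyn-1-ol (anti) | CC(C)(C)[Si](C)(C)OC[C@@H](C#CC#C/C=C/c1ccc2OC(C)(C)Oc2c1)[C@H](O)c1ccc2OC(C)(C)Oc2c1 | intermediate
18 | methyl (4R,5S)-4-[(tert-butyldimethylsilyloxy)methyl]-5-(2,2-dimethyl-1,3-benzodioxol-5-yl)-2-[(3E)-4-(2,2-dimethyl-1,3-benzodioxol-5-yl)but-3-en-1-yn-1-yl]-4,5-dihydrofuran-3-carboxylate (trans) | CC(C)(C)[Si](C)(C)OC[C@H]1C(C(=O)OC)=C(C#C/C=C/c2ccc3OC(C)(C)Oc3c2)O[C@@H]1c1ccc2OC(C)(C)Oc2c1 | intermediate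
19 | (2S,3R)-3-[(tert-butyldimethylsilyloxy)methyl]-2-(2,2-dimethyl-1,3-benzodioxol-5-yl)-6-[(E)-2-(2,2-dimethyl-1,3-benzodioxol-5-yl)ethenyl]-2,3-dihydro-4H-furo[3,2-c]pyran-4-one | CC(C)(C)[Si](C)(C)OC[C@H]1c2c(cc(/C=C/c3ccc4OC(C)(C)Oc4c3)oc2=O)O[C@@H]1c1ccc2OC(C)(C)Oc2c1 | intermediate
20 | (2S,3R)-3-(hydroxymethyl)-2-(2,2-dimethyl-1,3-benzodioxol-5-yl)-6-[(E)-2-(2,2-dimethyl-1,3-benzodioxol-5-yl)ethenyl]-2,3-dihydro-4H-furo[3,2-c]pyran-4-one | OC[C@H]1c2c(cc(/C=C/c3ccc4OC(C)(C)Oc4c3)oc2=O)O[C@@H]1c1ccc2OC(C)(C)Oc2c1 | intermediate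
21 | (2S,3S)-2-(2,2-dimethyl-1,3-benzodioxol-5-yl)-6-[(E)-2-(2,2-dimethyl-1,3-benzodioxol-5-yl)ethenyl]-4-oxo-2,3-dihydro-4H-furo[3,2-c]pyran-3-carbaldehyde | O=C[C@H]1c2c(cc(/C=C/c3ccc4OC(C)(C)Oc4c3)oc2=O)O[C@@H]1c1ccc2OC(C)(C)Oc2c1 | intermediate
22 | 2,2,6-trimethyl-4H-1,3-dioxin-4-one | CC1=CC(=O)OC(C)(C)O1 | starting material
23 | lithium 2,2-dimethyl-6-methylidene-6H-1,3-dioxin-4-olate | [Li]OC1=CC(=C)OC(C)(C)O1 | intermediate (not isolated)
24 | trimethyl[(2,2-dimethyl-6-methylidene-6H-1,3-dioxin-4-yl)oxy]silane | C=C1C=C(O[Si](C)(C)C)OC(C)(C)O1 | intermediate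
25 | 6-{2-hydroxy-2-[(2S,3R)-2-(2,2-dimethyl-1,3-benzodioxol-5-yl)-6-[(E)-2-(2,2-dimethyl-1,3-benzodioxol-5-yl)ethenyl]-4-oxo-2,3-dihydro-4H-furo[3,2-c]pyran-3-yl]ethyl}-2,2-dimethyl-4H-1,3-dioxin-4-one (carbinol carbon undefined, both epimers) | CC1(C)OC(=O)C=C(CC(O)[C@H]2c3c(cc(/C=C/c4ccc5OC(C)(C)Oc5c4)oc3=O)O[C@@H]2c2ccc3OC(C)(C)Oc3c2)O1 | intermediate
26 | 6-{2-oxo-2-[(2S,3S)-2-(2,2-dimethyl-1,3-benzodioxol-5-yl)-6-[(E)-2-(2,2-dimethyl-1,3-benzodioxol-5-yl)ethenyl]-4-oxo-2,3-dihydro-4H-furo[3,2-c]pyran-3-yl]ethyl}-2,2-dimethyl-4H-1,3-dioxin-4-one | CC1(C)OC(=O)C=C(CC(=O)[C@H]2c3c(cc(/C=C/c4ccc5OC(C)(C)Oc5c4)oc3=O)O[C@@H]2c2ccc3OC(C)(C)Oc3c2)O1 | intermediate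
27 | 5-[(2S,3S)-2-(2,2-dimethyl-1,3-benzodioxol-5-yl)-6-[(E)-2-(2,2-dimethyl-1,3-benzodioxol-5-yl)ethenyl]-4-oxo-2,3-dihydro-4H-furo[3,2-c]pyran-3-yl]-3,5-dioxopent-1-en-1-one (acylketene) | O=C=CC(=O)CC(=O)[C@H]1c2c(cc(/C=C/c3ccc4OC(C)(C)Oc4c3)oc2=O)O[C@@H]1c1ccc2OC(C)(C)Oc2c1 | intermediate (not isolated)
28 | (2S,3S)-2-(2,2-dimethyl-1,3-benzodioxol-5-yl)-6-[(E)-2-(2,2-dimethyl-1,3-benzodioxol-5-yl)ethenyl]-3-(4-hydroxy-2-oxo-2H-pyran-6-yl)-2,3-dihydro-4H-furo[3,2-c]pyran-4-one | O=c1cc(O)cc([C@H]2c3c(cc(/C=C/c4ccc5OC(C)(C)Oc5c4)oc3=O)O[C@@H]2c2ccc3OC(C)(C)Oc3c2)o1 | intermediate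
29 | hypholomine B, (2S,3S)-2-(3,4-dihydroxyphenyl)-6-[(E)-2-(3,4-dihydroxyphenyl)ethenyl]-3-(4-hydroxy-2-oxo-2H-pyran-6-yl)-2,3-dihydro-4H-furo[3,2-c]pyran-4-one | O=c1cc(O)cc([C@H]2c3c(cc(/C=C/c4ccc(O)c(O)c4)oc3=O)O[C@@H]2c2ccc(O)c(O)c2)o1 | target

**Step count**

Total: 21 steps. Longest linear sequence: 16 steps (from 6 through steps 5–16 and 18–21 to 29).

**Steps most likely to fail**

Step 13. The C3a–palladium intermediate may be protonated before CO inserts, which would give the uncarbonylated dihydrofuran. Pd(II) in methanol may also react further at the distal enyne or loosen the silyl ether. The fallback makes the same two bonds in two known operations. Starting from 17, 5-endo-dig iodocyclisation (I2, NaHCO3, MeCN, 0 °C) should give the vinyl iodide (2S,3R)-3-(TBSOCH2)-2-Ar-4-iodo-5-[(3E)-4-Ar-but-3-en-1-yn-1-yl]-2,3-dihydrofuran F1. Pd(0)-catalysed methoxycarbonylation of the C–I bond (PdCl2(PPh3)2, CO 1 atm, Et3N, MeOH–DMF, 50 °C) should then give 18, where the route is rejoined.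

Step 14. The cyclisation may stall at the 2-methoxypyrylium stage because the methyl group is not released and the gold is not turned over. The Lewis-acidic medium may also strip the silyl ether. The fallback replaces π-acid catalysis by electrophilic cyclisation. Starting from 18, iodine (CH2Cl2, rt) should induce 6-endo-dig iodolactonisation, with iodide removing the methyl group, to give (2S,3R)-3-(TBSOCH2)-7-iodo-2-Ar-6-[(E)-2-Ar-ethenyl]-2,3-dihydro-4H-furo[3,2-c]pyran-4-one F2. Reductive removal of the C7 iodine (Bu3SnH, Pd(PPh3)4 cat., THF, rt) should then give 19.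

Step 16. Once C3 carries a formyl group, C3 may epimerise and the ring oxygen O1 may be lost by β-elimination (retro-oxa-Michael opening of the dihydrofuran). This can happen during the oxidation, on handling, or in the aldol of step 18. The fallback never isolates the aldehyde and builds the side chain by acylation. Starting from 20, direct oxidation (TEMPO cat., PhI(OAc)2, MeCN–H2O, rt) should give (2S,3S)-2-Ar-6-[(E)-2-Ar-ethenyl]-4-oxo-2,3-dihydro-4H-furo[3,2-c]pyran-3-carboxylic acid F3. Carbonyldiimidazole (THF, rt) should convert it into the acyl imidazole 1-{[(2S,3S)-2-Ar-6-((E)-2-Ar-ethenyl)-4-oxo-2,3-dihydro-4H-furo[3,2-c]pyran-3-yl]carbonyl}imidazole F4. F4 is added at −78 °C to lithium dienolate 23 (from 22 and LiHMDS, 2.2 equiv, THF) for γ-C-acylation, which should give 26 and rejoin the route.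

**Further compounds**

F1 | step 13 | (2S,3R)-3-[(tert-butyldimethylsilyloxy)methyl]-2-(2,2-dimethyl-1,3-benzodioxol-5-yl)-4-iodo-5-[(3E)-4-(2,2-dimethyl-1,3-benzodioxol-5-yl)but-3-en-1-yn-1-yl]-2,3-dihydrofuran | CC(C)(C)[Si](C)(C)OC[C@H]1C(I)=C(C#C/C=C/c2ccc3OC(C)(C)Oc3c2)O[C@@H]1c1ccc2OC(C)(C)Oc2c1
F2 | step 14 | (2S,3R)-3-[(tert-butyldimethylsilyloxy)methyl]-7-iodo-2-(2,2-dimethyl-1,3-benzodioxol-5-yl)-6-[(E)-2-(2,2-dimethyl-1,3-benzodioxol-5-yl)ethenyl]-2,3-dihydro-4H-furo[3,2-c]pyran-4-one | CC(C)(C)[Si](C)(C)OC[C@H]1c2c(c(I)c(/C=C/c3ccc4OC(C)(C)Oc4c3)oc2=O)O[C@@H]1c1ccc2OC(C)(C)Oc2c1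
F3 | step 16 | (2S,3S)-2-(2,2-dimethyl-1,3-benzodioxol-5-yl)-6-[(E)-2-(2,2-dimethyl-1,3-benzodioxol-5-yl)ethenyl]-4-oxo-2,3-dihydro-4H-furo[3,2-c]pyran-3-carboxylic acid | OC(=O)[C@H]1c2c(cc(/C=C/c3ccc4OC(C)(C)Oc4c3)oc2=O)O[C@@H]1c1ccc2OC(C)(C)Oc2c1
F4 | step 16 | 1-{[(2S,3S)-2-(2,2-dimethyl-1,3-benzodioxol-5-yl)-6-[(E)-2-(2,2-dimethyl-1,3-benzodioxol-5-yl)ethenyl]-4-oxo-2,3-dihydro-4H-furo[3,2-c]pyran-3-yl]carbonyl}-1H-imidazole | O=C(n1ccnc1)[C@H]1c2c(cc(/C=C/c3ccc4OC(C)(C)Oc4c3)oc2=O)O[C@@H]1c1ccc2OC(C)(C)Oc2c1
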